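## Retrosynthetic overview

1. Last ring: the carbocycle of target 28 is closed by a Dieckmann condensation (C6–C7) of keto ester 26, a dihydropyranone that carries the C5 acyl group and the C8 quaternary ester side by side.
2. First ring: the dihydropyranone (O1–C8a) comes from acid cyclodehydration of δ-hydroxy-β-diketone 23 while C5 is still a silyl-protected carbinol, so only the C8a carbonyl can take the pyran oxygen.
3. Key C–C bond (C4a–C4): intermolecular aldol of the lithium enolate of ketone 16 (C8 fragment) with aldehyde 19 (C2 fragment), then oxidation. The C4a–C5 bond comes from an earlier aldol of keto ester 7 with 5-methylhex-4-enal 13.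
4. Stereocentres: C8 from a double Fráter–Seebach alkylation (geranyl, then methyl) of ethyl (S)-3-hydroxybutanoate 1, then oxidation to 7. C2 comes from the same hydroxy ester via 19, and its C–O bond is never broken.

Assumption: the target is taken as the drawn enol tautomer, chromene numbering (O1, C2, C3, C4, C4a, C5–C8, C8a) is used for all intermediates, geranyl = (2E)-3,7-dimethylocta-2,6-dien-1-yl, and carbinol centres that are oxidised later are carried as epimer mixtures.

## Route

Step 1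
Reactants: 1 ethyl (S)-3-hydroxybutanoate; 2 geranyl bromide
Product: 4 ethyl (2S,3S)-2-geranyl-3-hydroxybutanoate, via dilithium alkoxide-enolate 3 (not isolated)
Conditions: LiN(iPr)2 (2.2 eq), THF, −78 → −20 °C; then 2, DMPU, −78 → 0 °C; AcOH quench
Reagents that add atoms: none
Why: Fráter–Seebach alkylation: the chelated dilithium alkoxide-enolate is alkylated by the allylic bromide on the face anti to the C3 methyl group, which sets C2 as S (anti, about 95:5 dr).

Step 2
Reactants: 4 ethyl (2S,3S)-2-geranyl-3-hydroxybutanoate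
Product: 6 ethyl (2R,3S)-2-geranyl-3-hydroxy-2-methylbutanoate, via dilithium alkoxide-enolate 5 (not isolated)
Conditions: LiN(iPr)2 (2.3 eq), THF, −78 → −20 °C; then CH3I, DMPU, −78 → 0 °C; AcOH quench
Reagents that add atoms: iodomethane, CI
Why: Second Fráter–Seebach alkylation: the same lithium chelate again delivers the electrophile anti to the C3 methyl group, so methyl takes the place geranyl took in step 1 and the quaternary carbon (future C8) is set as R with about 9:1 dr, the minor epimer being removed by chromatography at this diastereomeric stage.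

Step 3
Reactants: 6 ethyl (2R,3S)-2-geranyl-3-hydroxy-2-methylbutanoate
Product: 7 ethyl (2R,4E)-2-acetyl-2,5,9-trimethyldeca-4,8-dienoate
Conditions: DMP, pyridine, CH2Cl2, 0 °C → rt
Reagents that add atoms: none
Why: Dess–Martin oxidation of the secondary alcohol gives the β-keto ester whose quaternary α-carbon cannot epimerise and whose two arms are now distinct (acetyl = future C8a/C4a, ester = future C7).

Step 4
Reactants: 8 2-methylbut-3-en-2-ol; 9 triethyl orthoacetate
Product: 11 ethyl 5-methylhex-4-enoate, via ketene acetal 10 (not isolated)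
Conditions: EtCO2H (cat.), 140 °C, distil off EtOH
Reagents that add atoms: none
Why: Johnson–Claisen rearrangement: acid-catalysed exchange gives the ketene acetal, whose [3,3]-sigmatropic shift delivers the γ,δ-unsaturated ester with the trisubstituted alkene.

Step 5
Reactants: 11 ethyl 5-methylhex-4-enoate
Product: 13 5-methylhex-4-enal, via aluminium hemiacetal 12 (not isolated)
Conditions: iBu2AlH (1.1 eq), CH2Cl2, −78 °C; then MeOH, H2O
Reagents that add atoms: none
Why: Partial ester reduction: the tetrahedral aluminium hemiacetal is stable at −78 °C and releases the aldehyde only on aqueous work-up.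

Step 6
Reactants: 7 ethyl (2R,4E)-2-acetyl-2,5,9-trimethyldeca-4,8-dienoate; 13 5-methylhex-4-enal
Product: 15 ethyl (2R,4E)-2-(3-hydroxy-7-methyloct-6-enoyl)-2,5,9-trimethyldeca-4,8-dienoate (C5 epimers), via lithium enolate 14 (not isolated)
Conditions: LiN(iPr)2 (1.05 eq), THF, −78 °C; then 13, −78 °C; AcOH quench at −78 °C
Reagents that add atoms: none
Why: Intermolecular aldol addition: the acetyl CH3 is the only enolisable position of 7 and its lithium enolate adds to the unhindered aldehyde at −78 °C, the new carbinol (future C5) forming as an inconsequential epimer mixture because it is oxidised in step 14.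

Step 7
Reactants: 15 ethyl (2R,4E)-2-(3-hydroxy-7-methyloct-6-enoyl)-2,5,9-trimethyldeca-4,8-dienoate
Product: 16 ethyl (2R,4E)-2-[3-(tert-butyldimethylsilyloxy)-7-methyloct-6-enoyl]-2,5,9-trimethyldeca-4,8-dienoate
Conditions: TBSOTf, 2,6-lutidine, CH2Cl2, −78 °C
Reagents that add atoms: tert-butyldimethylsilyl trifluoromethanesulfonate, CC(C)(C)[Si](C)(C)OS(=O)(=O)C(F)(F)F
Why: Silyl triflate protection of the hindered aldol hydroxyl at low temperature avoids retro-aldol, and keeping C5 as a protected carbinol leaves C8a as the only carbonyl that can later accept the pyran oxygen.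

Step 8
Reactants: 1 ethyl (S)-3-hydroxybutanoate
Product: 17 ethyl (S)-3-(triethylsilyloxy)butanoate
Conditions: TESCl, imidazole, CH2Cl2, 0 °C → rt
Reagents that add atoms: chlorotriethylsilane, CC[Si](CC)(CC)Cl
Why: Standard silylation of the secondary alcohol; the TES ether is chosen because mild acid removes it in the presence of a TBS ether, and the stereocentre (future C2, S) is not touched.

Step 9
Reactants: 17 ethyl (S)-3-(triethylsilyloxy)butanoate
Product: 19 (S)-3-(triethylsilyloxy)butanal, via aluminium hemiacetal 18 (not isolated)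
Conditions: iBu2AlH (1.1 eq), CH2Cl2, −78 °C; then MeOH, H2O
Reagents that add atoms: none
Why: Partial ester reduction with iBu2AlH at −78 °C via the stable aluminium hemiacetal gives the β-silyloxy aldehyde without affecting the stereocentre.

Step 10
Reactants: 16 ethyl (2R,4E)-2-[3-(tert-butyldimethylsilyloxy)-7-methyloct-6-enoyl]-2,5,9-trimethyldeca-4,8-dienoate; 19 (S)-3-(triethylsilyloxy)butanal
Product: 21 ethyl (2R,4E)-2-{3-(tert-butyldimethylsilyloxy)-2-[(3S)-1-hydroxy-3-(triethylsilyloxy)butyl]-7-methyloct-6-enoyl}-2,5,9-trimethyldeca-4,8-dienoate (diastereomer mixture), via lithium enolate 20 (not isolated)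
Conditions: LiN(iPr)2 (1.1 eq), THF, −78 °C; then 19, −78 °C; AcOH quench at −78 °C
Reagents that add atoms: none
Why: Key intermolecular aldol addition that joins the C8 fragment to the C2 fragment through the C4a–C4 bond: C4a is the only enolisable carbon of 16, its β-silyloxy lithium enolate is stable at −78 °C, and the aldehyde is far more electrophilic than the neopentyl ester, while the new C4a and C4 centres need no control because both are erased in steps 11 and 12.

Step 11
Reactants: 21 aldol adduct (diastereomer mixture)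
Product: 22 ethyl (2R,4E)-2-{3-(tert-butyldimethylsilyloxy)-7-methyl-2-[(3S)-3-(triethylsilyloxy)butanoyl]oct-6-enoyl}-2,5,9-trimethyldeca-4,8-dienoate
Conditions: DMP, pyridine, CH2Cl2, 0 °C → rt
Reagents that add atoms: none
Why: Dess–Martin oxidation converts the β-hydroxy ketone into the 1,3-diketone under buffered non-basic conditions that leave both silyl ethers in place.

Step 12
Reactants: 22 silyl-protected β-diketone
Product: 24 ethyl (2R,4E)-2-{(2S)-5-[1-(tert-butyldimethylsilyloxy)-5-methylhex-4-en-1-yl]-2-methyl-4-oxo-3,4-dihydro-2H-pyran-6-yl}-2,5,9-trimethyldeca-4,8-dienoate, via hydroxy diketone 23 (not isolated)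
Conditions: PPTS, MeOH, 0 °C; then TsOH·H2O (cat.), 4 Å MS, CH2Cl2, rt
Reagents that add atoms: none
Why: Acid cyclodehydration to a 2,3-dihydro-4H-pyran-4-one: mild acid cleaves only the TES ether, the freed δ-hydroxyl closes a six-membered hemiketal on the 1,5-related C8a carbonyl (C5 is only a protected carbinol) and loss of water gives the vinylogous ester, so O1 is fixed on C8a and C2 stays S because its C–O bond is never broken.

Step 13
Reactants: 24 C5-silyloxy dihydropyranone ester
Product: 25 ethyl (2R,4E)-2-[(2S)-5-(1-hydroxy-5-methylhex-4-en-1-yl)-2-methyl-4-oxo-3,4-dihydro-2H-pyran-6-yl]-2,5,9-trimethyldeca-4,8-dienoate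
Conditions: HF·pyridine, pyridine, THF, 0 °C → rt; crude used at once
Reagents that add atoms: none
Why: Desilylation with pyridine-buffered HF·pyridine frees the C5 alcohol without base, which would open the dihydropyranone, and the crude alcohol is oxidised at once to forestall lactonisation onto the neighbouring ester.

Step 14
Reactants: 25 C5 alcohol
Product: 26 ethyl (2R,4E)-2-[(2S)-2-methyl-5-(5-methylhex-4-enoyl)-4-oxo-3,4-dihydro-2H-pyran-6-yl]-2,5,9-trimethyldeca-4,8-dienoate
Conditions: DMP, pyridine, CH2Cl2, 0 °C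
Reagents that add atoms: none
Why: Dess–Martin oxidation of the allylic alcohol gives the C5 ketone and merges the two C5 epimers into one compound.

Step 15
Reactants: 26 keto ester
Product: 28 (2S,8R)-8-geranyl-5-hydroxy-2,8-dimethyl-6-(3-methylbut-2-en-1-yl)-2,3-dihydro-4H-chromene-4,7(8H)-dione, via lithium enolate 27 (not isolated)
Conditions: LiN(SiMe3)2 (2.3 eq), THF, −78 → −30 °C; then AcOH
Reagents that add atoms: none
Why: Dieckmann (intramolecular Claisen) condensation: the kinetically formed C6 enolate of the C5 ketone attacks the cis-held ester through a six-membered transition state and deprotonation of the resulting cyclic β-triketone drives the closure, neither C2 nor C8 being involved, so acidification gives the target as its enol.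

## Compound list

1 | ethyl (S)-3-hydroxybutanoate | C[C@H](O)CC(=O)OCC | starting material
2 | geranyl bromide, (2E)-1-bromo-3,7-dimethylocta-2,6-diene | CC(C)=CCC/C(C)=C/CBr | starting material
3 | dilithium alkoxide-enolate of 1 | C[C@H](O[Li])C=C(O[Li])OCC | intermediate
4 | ethyl (2S,3S)-2-[(2E)-3,7-dimethylocta-2,6-dien-1-yl]-3-hydroxybutanoate | C[C@H](O)[C@H](C/C=C(\C)CCC=C(C)C)C(=O)OCC | intermediate
5 | dilithium alkoxide-enolate of 4 | C[C@H](O[Li])C(C/C=C(\C)CCC=C(C)C)=C(O[Li])OCC | intermediate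
6 | ethyl (2R,3S)-2-[(2E)-3,7-dimethylocta-2,6-dien-1-yl]-3-hydroxy-2-methylbutanoate | C[C@H](O)[C@@](C)(C/C=C(\C)CCC=C(C)C)C(=O)OCC | intermediate
7 | ethyl (2R,4E)-2-acetyl-2,5,9-trimethyldeca-4,8-dienoate | CC(=O)[C@@](C)(C/C=C(\C)CCC=C(C)C)C(=O)OCC | intermediate
8 | 2-methylbut-3-en-2-ol | CC(C)(O)C=C | starting material
9 | triethyl orthoacetate (1,1,1-triethoxyethane) | CC(OCC)(OCC)OCC | starting material
10 | 1-ethoxy-1-[(2-methylbut-3-en-2-yl)oxy]ethene (mixed ketene acetal) | C=C(OCC)OC(C)(C)C=C | intermediate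
11 | ethyl 5-methylhex-4-enoate | CC(C)=CCCC(=O)OCC | intermediate
12 | diisobutylaluminium hemiacetal of 11 | CC(C)=CCCC(OCC)O[Al](CC(C)C)CC(C)C | intermediate
13 | 5-methylhex-4-enal | CC(C)=CCCC=O | intermediate
14 | lithium enolate of 7 (acetyl group as CH2=C(OLi)) | C=C(O[Li])[C@@](C)(C/C=C(\C)CCC=C(C)C)C(=O)OCC | intermediate
15 | ethyl (2R,4E)-2-(3-hydroxy-7-methyloct-6-enoyl)-2,5,9-trimethyldeca-4,8-dienoate (epimers at the carbinol, future C5) | CC(C)=CCCC(O)CC(=O)[C@@](C)(C/C=C(\C)CCC=C(C)C)C(=O)OCC | intermediate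
16 | ethyl (2R,4E)-2-[3-(tert-butyldimethylsilyloxy)-7-methyloct-6-enoyl]-2,5,9-trimethyldeca-4,8-dienoate | CC(C)=CCCC(O[Si](C)(C)C(C)(C)C)CC(=O)[C@@](C)(C/C=C(\C)CCC=C(C)C)C(=O)OCC | intermediate
17 | ethyl (S)-3-(triethylsilyloxy)butanoate | C[C@H](O[Si](CC)(CC)CC)CC(=O)OCC | intermediate
18 | diisobutylaluminium hemiacetal of 17 | C[C@H](O[Si](CC)(CC)CC)CC(OCC)O[Al](CC(C)C)CC(C)C | intermediate
19 | (S)-3-(triethylsilyloxy)butanal | C[C@H](O[Si](CC)(CC)CC)CC=O | intermediate
20 | lithium enolate of 16 (C8a–O–Li, C8a=C4a) | CC(C)=CCCC(O[Si](C)(C)C(C)(C)C)C=C(O[Li])[C@@](C)(C/C=C(\C)CCC=C(C)C)C(=O)OCC | intermediate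
21 | ethyl (2R,4E)-2-{3-(tert-butyldimethylsilyloxy)-2-[(3S)-1-hydroxy-3-(triethylsilyloxy)butyl]-7-methyloct-6-enoyl}-2,5,9-trimethyldeca-4,8-dienoate (diastereomer mixture) | CC(C)=CCCC(O[Si](C)(C)C(C)(C)C)C(C(O)C[C@H](C)O[Si](CC)(CC)CC)C(=O)[C@@](C)(C/C=C(\C)CCC=C(C)C)C(=O)OCC | intermediate
22 | ethyl (2R,4E)-2-{3-(tert-butyldimethylsilyloxy)-7-methyl-2-[(3S)-3-(triethylsilyloxy)butanoyl]oct-6-enoyl}-2,5,9-trimethyldeca-4,8-dienoate | CC(C)=CCCC(O[Si](C)(C)C(C)(C)C)C(C(=O)C[C@H](C)O[Si](CC)(CC)CC)C(=O)[C@@](C)(C/C=C(\C)CCC=C(C)C)C(=O)OCC | intermediate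
23 | ethyl (2R,4E)-2-{3-(tert-butyldimethylsilyloxy)-2-[(3S)-3-hydroxybutanoyl]-7-methyloct-6-enoyl}-2,5,9-trimethyldeca-4,8-dienoate | CC(C)=CCCC(O[Si](C)(C)C(C)(C)C)C(C(=O)C[C@H](C)O)C(=O)[C@@](C)(C/C=C(\C)CCC=C(C)C)C(=O)OCC | intermediate
24 | ethyl (2R,4E)-2-{(2S)-5-[1-(tert-butyldimethylsilyloxy)-5-methylhex-4-en-1-yl]-2-methyl-4-oxo-3,4-dihydro-2H-pyran-6-yl}-2,5,9-trimethyldeca-4,8-dienoate | C[C@H]1CC(=O)C(C(O[Si](C)(C)C(C)(C)C)CCC=C(C)C)=C(O1)[C@@](C)(C/C=C(\C)CCC=C(C)C)C(=O)OCC | intermediate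
25 | ethyl (2R,4E)-2-[(2S)-5-(1-hydroxy-5-methylhex-4-en-1-yl)-2-methyl-4-oxo-3,4-dihydro-2H-pyran-6-yl]-2,5,9-trimethyldeca-4,8-dienoate | C[C@H]1CC(=O)C(C(O)CCC=C(C)C)=C(O1)[C@@](C)(C/C=C(\C)CCC=C(C)C)C(=O)OCC | intermediate
26 | ethyl (2R,4E)-2-[(2S)-2-methyl-5-(5-methylhex-4-enoyl)-4-oxo-3,4-dihydro-2H-pyran-6-yl]-2,5,9-trimethyldeca-4,8-dienoate | C[C@H]1CC(=O)C(C(=O)CCC=C(C)C)=C(O1)[C@@](C)(C/C=C(\C)CCC=C(C)C)C(=O)OCC | intermediate
27 | lithium enolate of 26 (C6 enolate of the C5 ketone) | C[C@H]1CC(=O)C(C(O[Li])=CCC=C(C)C)=C(O1)[C@@](C)(C/C=C(\C)CCC=C(C)C)C(=O)OCC | intermediate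
28 | (2S,8R)-8-[(2E)-3,7-dimethylocta-2,6-dien-1-yl]-5-hydroxy-2,8-dimethyl-6-(3-methylbut-2-en-1-yl)-2,3-dihydro-4H-chromene-4,7(8H)-dione (CNP0172889.1) | CC(C)=CCC/C(C)=C/C[C@@]1(C)C(=O)C(CC=C(C)C)=C(O)C2=C1O[C@@H](C)CC2=O | target

## Step count and risks

Total steps: 15. Longest linear sequence: 11 steps (steps 1, 2, 3, 6, 7, 10, 11, 12, 13, 14, 15).

Step 12 is the most likely to fail. The C8a carbonyl of 22 sits between a quaternary and a tertiary carbon, so ring closure may be slow and acid may instead expel the C5 silyloxy group. The fallback builds the pyranone before C5 is attached. It sets out from 7: the lithium enolate of 7 (LiN(iPr)2, THF, −78 °C) is added to aldehyde 19 to give β-hydroxy ketone F1. DMP gives β-diketone F2, and PPTS/MeOH then TsOH closes the unhindered, C4a-unsubstituted dihydropyranone F3. Electrophilic iodination at the vinylogous-ester α-carbon (N-iodosuccinimide, MeCN, 0 °C) gives iodide F4. A Nozaki–Hiyama–Kishi coupling with aldehyde 13 (CrCl2, NiCl2 cat., DMF) then forms the C4a–C5 bond and comes back to the route at 25.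

Step 13 is the second risk. The freed C5 hydroxyl is held cis to the ethyl ester by the C4a=C8a double bond and may lactonise before it can be oxidised. The fallback accepts the lactone and opens it with an amide nucleophile. It sets out from 24: HF·pyridine followed by CSA (cat.) gives bicyclic δ-lactone F5. AlMe3 and MeNHOMe·HCl open it to hydroxy Weinreb amide F6, which DMP oxidises to keto amide F7. LiN(SiMe3)2 at −78 °C then closes the carbocycle by acylation of the C6 enolate with the Weinreb amide, and the fallback comes back to the route at 28.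

Step 15 is the third risk. Deprotonation at C3 instead of C6 can open the dihydropyranone by retro-oxa-Michael reaction, which would scramble C2, and the neopentyl ester is a sluggish electrophile. The fallback closes the ring by an intramolecular aldol on an aldehyde under catalytic weak base and then oxidises. It sets out from 24: excess iBu2AlH reduces the ester to CH2OH and the pyranone carbonyl to the allylic alcohol, giving diol F8. MnO2 reoxidises only the allylic C4 alcohol to give hydroxymethyl pyranone F9, and HF·pyridine frees the C5 alcohol to give diol F10. MnO2 oxidises the allylic C5 alcohol to hydroxy ketone F11, and DMP oxidises the primary alcohol to keto aldehyde F12. DBU (cat.) in CH2Cl2 at 0 °C effects the six-membered aldol to β-hydroxy ketone F13, and DMP oxidation of this β-hydroxy ketone comes back to the route at 28.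

## Further compounds

F1 | step 12 | ethyl (2R,4E)-2-[(5S)-3-hydroxy-5-(triethylsilyloxy)hexanoyl]-2,5,9-trimethyldeca-4,8-dienoate (carbinol epimers) | C[C@H](O[Si](CC)(CC)CC)CC(O)CC(=O)[C@@](C)(C/C=C(\C)CCC=C(C)C)C(=O)OCC
F2 | step 12 | ethyl (2R,4E)-2-[(5S)-3-oxo-5-(triethylsilyloxy)hexanoyl]-2,5,9-trimethyldeca-4,8-dienoate | C[C@H](O[Si](CC)(CC)CC)CC(=O)CC(=O)[C@@](C)(C/C=C(\C)CCC=C(C)C)C(=O)OCC
F3 | step 12 | ethyl (2R,4E)-2-[(2S)-2-methyl-4-oxo-3,4-dihydro-2H-pyran-6-yl]-2,5,9-trimethyldeca-4,8-dienoate | C[C@H]1CC(=O)C=C(O1)[C@@](C)(C/C=C(\C)CCC=C(C)C)C(=O)OCC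
F4 | step 12 | ethyl (2R,4E)-2-[(2S)-5-iodo-2-methyl-4-oxo-3,4-dihydro-2H-pyran-6-yl]-2,5,9-trimethyldeca-4,8-dienoate | C[C@H]1CC(=O)C(I)=C(O1)[C@@](C)(C/C=C(\C)CCC=C(C)C)C(=O)OCC
F5 | step 13 | bicyclic δ-lactone of 25 (C5 oxygen acylated by C7, pyranone ring and both stereocentres as in 25, C5 epimers) | C[C@H]1CC(=O)C2=C(O1)[C@@](C)(C/C=C(\C)CCC=C(C)C)C(=O)OC2CCC=C(C)C
F6 | step 13 | N-methoxy-N-methyl amide analogue of 25 (CON(OMe)Me in place of CO2Et) | C[C@H]1CC(=O)C(C(O)CCC=C(C)C)=C(O1)[C@@](C)(C/C=C(\C)CCC=C(C)C)C(=O)N(C)OC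
F7 | step 13 | N-methoxy-N-methyl amide analogue of 26 (CON(OMe)Me in place of CO2Et) | C[C@H]1CC(=O)C(C(=O)CCC=C(C)C)=C(O1)[C@@](C)(C/C=C(\C)CCC=C(C)C)C(=O)N(C)OC
F8 | step 15 | diol from 24 with CO2Et reduced to CH2OH and the C4 carbonyl reduced to CHOH (C5 silyl ether kept) | C[C@H]1CC(O)C(C(O[Si](C)(C)C(C)(C)C)CCC=C(C)C)=C(O1)[C@@](C)(C/C=C(\C)CCC=C(C)C)CO
F9 | step 15 | analogue of 24 with CH2OH in place of CO2Et | C[C@H]1CC(=O)C(C(O[Si](C)(C)C(C)(C)C)CCC=C(C)C)=C(O1)[C@@](C)(C/C=C(\C)CCC=C(C)C)CO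
F10 | step 15 | analogue of 25 with CH2OH in place of CO2Et | C[C@H]1CC(=O)C(C(O)CCC=C(C)C)=C(O1)[C@@](C)(C/C=C(\C)CCC=C(C)C)CO
F11 | step 15 | analogue of 26 with CH2OH in place of CO2Et | C[C@H]1CC(=O)C(C(=O)CCC=C(C)C)=C(O1)[C@@](C)(C/C=C(\C)CCC=C(C)C)CO
F12 | step 15 | analogue of 26 with CHO in place of CO2Et | C[C@H]1CC(=O)C(C(=O)CCC=C(C)C)=C(O1)[C@@](C)(C/C=C(\C)CCC=C(C)C)C=O
F13 | step 15 | 7-hydroxy-6,7-dihydro form of 28 (C7 carbinol, C6 sp3, C5 ketone, epimers at C6 and C7) | CC(C)=CCC/C(C)=C/C[C@@]1(C)C(O)C(CC=C(C)C)C(=O)C2=C1O[C@@H](C)CC2=O
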